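**Plan**

- Retrosynthesis: the C5 acetyl group is traced back to a benzyl ester (through the acid and a Weinreb amide), one indole nitrogen is given a Boc group, and the pyrrole is cut at N1–C2 and at C3–C4.
- Enabling feature: N1, C2 (with its CO2Me) and C3 (with its indol-3-yl) are the ketone carbon, ester and methylene carbon of methyl indol-3-ylpyruvate. N1, C5 and C4 (with its indol-3-yl) are the amine, α-carbon and aryl ketone of an α-amino β-keto ester.
- Forward: the pyruvate ester 2 (one step) and the oximino keto ester 8 (three steps from 1-Boc-indole-3-carbaldehyde) are made separately. A zinc-mediated Knorr condensation joins them and closes the pyrrole, the only ring built; both indoles are bought.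
- The benzyl ester is then converted into the acetyl group (hydrogenolysis, Weinreb amide, MeMgBr) and the Boc group is removed.
- Stereochemistry: the target has no stereocentre; the oxime geometry and the transient α-carbon of the amino ketone vanish on aromatisation.

Key step: step 5

Remark on the chemistry: only the indole of the amino ketone partner carries N-Boc, where it is needed to keep the 3-acylindole electrophilic. The pyruvate partner is used with its free N–H, and oxime 8 is used as the E/Z mixture that forms.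

**Step 1**
Reactants: 1 indole-3-pyruvic acid
Product: 2 methyl 3-(1H-indol-3-yl)-2-oxopropanoate (largely enolised)
Conditions: MeI (1.1 equiv), KHCO3 (1.1 equiv), DMF, 0 °C → rt, dark
Reagents that add atoms: iodomethane, CI
Why: Carboxylate O-alkylation (SN2 esterification), in which bicarbonate should deprotonate only the α-keto acid and not the enol O–H or the indole N–H, so that MeI methylates the carboxylate alone.

**Step 2**
Reactants: 3 tert-butyl 3-formyl-1H-indole-1-carboxylate
Product: 4 1-(tert-butoxycarbonyl)-1H-indole-3-carboxylic acid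
Conditions: NaClO2, NaH2PO4, 2-methyl-2-butene, t-BuOH/THF/H2O, 0 °C → rt
Reagents that add atoms: sodium chlorite, [Na+].[O-]Cl=O
Why: Pinnick oxidation, in which buffered chlorous acid takes the aldehyde to the acid without touching the N-Boc group while 2-methyl-2-butene traps HOCl before it can chlorinate the indole.

**Step 3**
Reactants: 4 1-(tert-butoxycarbonyl)-1H-indole-3-carboxylic acid; 5 monobenzyl malonate (used as its magnesium salt)
Product: 7 benzyl 3-[1-(tert-butoxycarbonyl)-1H-indol-3-yl]-3-oxopropanoate, via acyl imidazolide 6 (not isolated)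
Conditions: CDI, THF, rt; then Mg(O2CCH2CO2Bn)2 (from 5 and Mg(OEt)2), THF, rt → 40 °C; cold 1 M HCl work-up
Reagents that add atoms: none
Why: Masamune–Brooks C-acylation, in which the neutral magnesium malonate is acylated by the imidazolide and loses CO2 to give the β-keto ester without any base strong enough to attack the N-Boc group.

**Step 4**
Reactants: 7 benzyl 3-[1-(tert-butoxycarbonyl)-1H-indol-3-yl]-3-oxopropanoate
Product: 8 benzyl 3-[1-(tert-butoxycarbonyl)-1H-indol-3-yl]-2-(hydroxyimino)-3-oxopropanoate (E/Z mixture, E isomer drawn)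
Conditions: NaNO2, AcOH/H2O, 5 °C → rt
Reagents that add atoms: sodium nitrite, [Na+].[O-]N=O
Why: Nitrosation of an active methylene, in which the enol of the β-keto ester captures the nitrosonium equivalent and the C-nitroso compound tautomerises to the oxime, the N-Boc-3-acylindole being too electron-poor to be nitrosated.

**Step 5**
Reactants: 8 benzyl 3-[1-(tert-butoxycarbonyl)-1H-indol-3-yl]-2-(hydroxyimino)-3-oxopropanoate; 2 methyl 3-(1H-indol-3-yl)-2-oxopropanoate (1.5 equiv)
Product: 11 5-benzyl 2-methyl 4-[1-(tert-butoxycarbonyl)-1H-indol-3-yl]-3-(1H-indol-3-yl)-1H-pyrrole-2,5-dicarboxylate, via amino ketone 9 (not isolated), via enamino ester 10 (not isolated)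
Conditions: Zn dust, NaOAc, AcOH, 60 → 80 °C; 8 added slowly to 2 and Zn
Reagents that add atoms: none
Why: Knorr pyrrole synthesis: zinc in acetic acid reduces the oxime of 8 to amino ketone 9, whose amine condenses with the keto group of the enolised pyruvate 2 to give enamino ester 10 (N1–C2); the enamine β-carbon, which carries the free indolyl group, then adds to the Boc-indolyl ketone (C3–C4) and two dehydrations aromatise the ring. The closest known reaction is the classical Knorr condensation of an α-oximino β-keto ester, reduced in situ, with an enolisable keto ester. The pyrrole closes by a 5-exo-trig aldol-type addition to the ketone with the enamine double bond inside the forming ring (5-(enolendo)-exo-trig), the mode of every Knorr closure. No stereocentre is created, since the α-carbon of 9 and the oxime geometry of 8 are lost on aromatisation. Cross-condensation has to win over dimerisation of 9 to a dihydropyrazine, which slow release of the amine beside an excess of 2 should secure, and the regiochemistry is fixed because 9 holds a single ketone (its other carbonyl is the benzyl ester) and 2 a single methylene. The N-Boc group stops the indol-3-yl ketone from behaving as a vinylogous amide, so it should stay electrophilic enough for the C–C closure.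

**Step 6**
Reactants: 11 5-benzyl 2-methyl 4-[1-(tert-butoxycarbonyl)-1H-indol-3-yl]-3-(1H-indol-3-yl)-1H-pyrrole-2,5-dicarboxylate
Product: 12 3-[1-(tert-butoxycarbonyl)-1H-indol-3-yl]-4-(1H-indol-3-yl)-5-(methoxycarbonyl)-1H-pyrrole-2-carboxylic acid
Conditions: H2 (1 atm), Pd/C (10 wt% Pd on carbon), EtOAc/MeOH, rt
Reagents that add atoms: none
Why: Hydrogenolysis of a benzyl ester over palladium on carbon, which at 1 atm should cleave only the benzylic C–O bond and leave the methyl ester, the N-Boc group and the indole and pyrrole rings intact.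

**Step 7**
Reactants: 12 3-[1-(tert-butoxycarbonyl)-1H-indol-3-yl]-4-(1H-indol-3-yl)-5-(methoxycarbonyl)-1H-pyrrole-2-carboxylic acid
Product: 14 methyl 4-[1-(tert-butoxycarbonyl)-1H-indol-3-yl]-3-(1H-indol-3-yl)-5-[methoxy(methyl)carbamoyl]-1H-pyrrole-2-carboxylate, via acyl imidazolide 13 (not isolated)
Conditions: CDI (1.1 equiv), THF, rt; then MeNH(OMe)·HCl, rt
Reagents that add atoms: N,O-dimethylhydroxylamine hydrochloride, CNOC.Cl
Why: Amide formation through CDI activation, in which the imidazolide of the pyrrole-2-carboxylic acid is aminolysed by N,O-dimethylhydroxylamine (its hydrochloride supplying the acid catalysis) to give the Weinreb amide.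

**Step 8**
Reactants: 14 methyl 4-[1-(tert-butoxycarbonyl)-1H-indol-3-yl]-3-(1H-indol-3-yl)-5-[methoxy(methyl)carbamoyl]-1H-pyrrole-2-carboxylate
Product: 15 methyl 5-acetyl-4-[1-(tert-butoxycarbonyl)-1H-indol-3-yl]-3-(1H-indol-3-yl)-1H-pyrrole-2-carboxylate
Conditions: MeMgBr (5 equiv), THF, −20 → 0 °C; aq. NH4Cl
Reagents that add atoms: methylmagnesium bromide, C[Mg]Br
Why: Weinreb ketone synthesis, in which MeMgBr first deprotonates the pyrrole and indole N–H groups and then adds once to the N-methoxy-N-methylamide to give a magnesium chelate that releases the methyl ketone only on quench, the methyl ester on the magnesiated pyrrole being too deactivated to react at 0 °C.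

**Step 9**
Reactants: 15 methyl 5-acetyl-4-[1-(tert-butoxycarbonyl)-1H-indol-3-yl]-3-(1H-indol-3-yl)-1H-pyrrole-2-carboxylate
Product: 16 methyl 5-acetyl-3,4-di(1H-indol-3-yl)-1H-pyrrole-2-carboxylate
Conditions: K2CO3 (cat.), MeOH/THF, 50 °C
Reagents that add atoms: none
Why: Base-catalysed methanolysis of an indole N-carbamate, in which methoxide attacks the Boc carbonyl and expels the indolide, freeing the indole without acid that could alkylate or cyclise the electron-rich bis(indolyl)pyrrole.

**Compound list**

1 | indole-3-pyruvic acid | OC(=O)C(=O)Cc1c[nH]c2ccccc12 | starting material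
2 | methyl 3-(1H-indol-3-yl)-2-oxopropanoate | COC(=O)C(=O)Cc1c[nH]c2ccccc12 | intermediate
3 | tert-butyl 3-formyl-1H-indole-1-carboxylate | O=Cc1cn(C(=O)OC(C)(C)C)c2ccccc12 | starting material
4 | 1-(tert-butoxycarbonyl)-1H-indole-3-carboxylic acid | OC(=O)c1cn(C(=O)OC(C)(C)C)c2ccccc12 | intermediate
5 | monobenzyl malonate (3-(benzyloxy)-3-oxopropanoic acid) | OC(=O)CC(=O)OCc1ccccc1 | starting material
6 | tert-butyl 3-(1H-imidazol-1-ylcarbonyl)-1H-indole-1-carboxylate | O=C(c1cn(C(=O)OC(C)(C)C)c2ccccc12)n1ccnc1 | intermediate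
7 | benzyl 3-[1-(tert-butoxycarbonyl)-1H-indol-3-yl]-3-oxopropanoate | O=C(CC(=O)c1cn(C(=O)OC(C)(C)C)c2ccccc12)OCc1ccccc1 | intermediate
8 | benzyl 3-[1-(tert-butoxycarbonyl)-1H-indol-3-yl]-2-(hydroxyimino)-3-oxopropanoate (E isomer drawn) | O=C(OCc1ccccc1)/C(=N/O)C(=O)c1cn(C(=O)OC(C)(C)C)c2ccccc12 | intermediate
9 | benzyl 2-amino-3-[1-(tert-butoxycarbonyl)-1H-indol-3-yl]-3-oxopropanoate (racemic) | NC(C(=O)OCc1ccccc1)C(=O)c1cn(C(=O)OC(C)(C)C)c2ccccc12 | intermediate
10 | methyl 2-({1-(benzyloxy)-3-[1-(tert-butoxycarbonyl)-1H-indol-3-yl]-1,3-dioxopropan-2-yl}amino)-3-(1H-indol-3-yl)prop-2-enoate (racemic, alkene geometry not defined) | COC(=O)C(=Cc1c[nH]c2ccccc12)NC(C(=O)OCc1ccccc1)C(=O)c1cn(C(=O)OC(C)(C)C)c2ccccc12 | intermediate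
11 | 5-benzyl 2-methyl 4-[1-(tert-butoxycarbonyl)-1H-indol-3-yl]-3-(1H-indol-3-yl)-1H-pyrrole-2,5-dicarboxylate | COC(=O)c1[nH]c(C(=O)OCc2ccccc2)c(-c2cn(C(=O)OC(C)(C)C)c3ccccc23)c1-c1c[nH]c2ccccc12 | intermediate
12 | 3-[1-(tert-butoxycarbonyl)-1H-indol-3-yl]-4-(1H-indol-3-yl)-5-(methoxycarbonyl)-1H-pyrrole-2-carboxylic acid | COC(=O)c1[nH]c(C(=O)O)c(-c2cn(C(=O)OC(C)(C)C)c3ccccc23)c1-c1c[nH]c2ccccc12 | intermediate
13 | methyl 4-[1-(tert-butoxycarbonyl)-1H-indol-3-yl]-5-(1H-imidazol-1-ylcarbonyl)-3-(1H-indol-3-yl)-1H-pyrrole-2-carboxylate | COC(=O)c1[nH]c(C(=O)n2ccnc2)c(-c2cn(C(=O)OC(C)(C)C)c3ccccc23)c1-c1c[nH]c2ccccc12 | intermediate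
14 | methyl 4-[1-(tert-butoxycarbonyl)-1H-indol-3-yl]-3-(1H-indol-3-yl)-5-[methoxy(methyl)carbamoyl]-1H-pyrrole-2-carboxylate | COC(=O)c1[nH]c(C(=O)N(C)OC)c(-c2cn(C(=O)OC(C)(C)C)c3ccccc23)c1-c1c[nH]c2ccccc12 | intermediate
15 | methyl 5-acetyl-4-[1-(tert-butoxycarbonyl)-1H-indol-3-yl]-3-(1H-indol-3-yl)-1H-pyrrole-2-carboxylate | COC(=O)c1[nH]c(C(C)=O)c(-c2cn(C(=O)OC(C)(C)C)c3ccccc23)c1-c1c[nH]c2ccccc12 | intermediate
16 | methyl 5-acetyl-3,4-di(1H-indol-3-yl)-1H-pyrrole-2-carboxylate | COC(=O)c1[nH]c(C(C)=O)c(-c2c[nH]c3ccccc23)c1-c1c[nH]c2ccccc12 | target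

**Step count**

Total steps: 9. Longest linear sequence: 8 steps (3 → 4 → 7 → 8 → 11 → 12 → 14 → 15 → 16); step 1 runs in parallel.

**Steps most likely to fail**

Step 5. The amino ketone may dimerise to a dihydropyrazine faster than it meets the pyruvate, zinc may reduce the α-keto ester, or the Boc group may be lost in warm acetic acid so that the C–C closure stalls. The fallback delivers the amino ketone as an isolated salt and uses no zinc. It sets out from acyl imidazolide 6, which would acylate the potassium enolate of benzyl N-(diphenylmethylene)glycinate (KOtBu, THF, −78 °C). This should give the Schiff base benzyl 3-[1-(tert-butoxycarbonyl)-1H-indol-3-yl]-2-[(diphenylmethylidene)amino]-3-oxopropanoate F1. Brief hydrolysis with 1 M HCl in THF at rt should release benzyl 2-amino-3-[1-(tert-butoxycarbonyl)-1H-indol-3-yl]-3-oxopropanoate hydrochloride F2. This salt would be condensed with 2 in AcOH buffered with NaOAc at 70 °C, and the route is rejoined at 11.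

Step 8. The Grignard reagent may also attack the methyl ester or the Boc carbonyl, or the polymagnesiated substrate may precipitate and stop the addition. Partial loss of Boc alone would be harmless, since it only anticipates step 9. The fallback avoids the organometallic reagent. It sets out from acyl imidazolide 13, which would be treated with Mg(O2CCH2CO2Bn)2 as in step 3 to give benzyl 3-{3-[1-(tert-butoxycarbonyl)-1H-indol-3-yl]-4-(1H-indol-3-yl)-5-(methoxycarbonyl)-1H-pyrrol-2-yl}-3-oxopropanoate F3. Hydrogenolysis (H2, Pd/C, EtOAc) should give the β-keto acid 3-{3-[1-(tert-butoxycarbonyl)-1H-indol-3-yl]-4-(1H-indol-3-yl)-5-(methoxycarbonyl)-1H-pyrrol-2-yl}-3-oxopropanoic acid F4. On gentle warming this should lose CO2, and the route is rejoined at 15.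

Step 3. The indole-3-carbonyl imidazolide is a deactivated electrophile, so acylation of the magnesium malonate may be slow enough for Boc transfer to imidazole to compete. The fallback sets out from acid 4, which would be coupled with Meldrum's acid (EDC·HCl, DMAP, CH2Cl2, 0 °C → rt). This should give the acyl Meldrum's acid tert-butyl 3-[(2,2-dimethyl-4,6-dioxo-1,3-dioxan-5-ylidene)(hydroxy)methyl]-1H-indole-1-carboxylate F5. Heating F5 with benzyl alcohol in toluene at 90 °C should open it with loss of acetone and CO2, and the route is rejoined at 7.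

**Further compounds**

F1 | step 5 | benzyl 3-[1-(tert-butoxycarbonyl)-1H-indol-3-yl]-2-[(diphenylmethylidene)amino]-3-oxopropanoate (racemic) | O=C(OCc1ccccc1)C(N=C(c1ccccc1)c1ccccc1)C(=O)c1cn(C(=O)OC(C)(C)C)c2ccccc12
F2 | step 5 | benzyl 2-amino-3-[1-(tert-butoxycarbonyl)-1H-indol-3-yl]-3-oxopropanoate hydrochloride (racemic) | Cl.NC(C(=O)OCc1ccccc1)C(=O)c1cn(C(=O)OC(C)(C)C)c2ccccc12
F3 | step 8 | benzyl 3-{3-[1-(tert-butoxycarbonyl)-1H-indol-3-yl]-4-(1H-indol-3-yl)-5-(methoxycarbonyl)-1H-pyrrol-2-yl}-3-oxopropanoate | COC(=O)c1[nH]c(C(=O)CC(=O)OCc2ccccc2)c(-c2cn(C(=O)OC(C)(C)C)c3ccccc23)c1-c1c[nH]c2ccccc12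
F4 | step 8 | 3-{3-[1-(tert-butoxycarbonyl)-1H-indol-3-yl]-4-(1H-indol-3-yl)-5-(methoxycarbonyl)-1H-pyrrol-2-yl}-3-oxopropanoic acid | COC(=O)c1[nH]c(C(=O)CC(=O)O)c(-c2cn(C(=O)OC(C)(C)C)c3ccccc23)c1-c1c[nH]c2ccccc12
F5 | step 3 | tert-butyl 3-[(2,2-dimethyl-4,6-dioxo-1,3-dioxan-5-ylidene)(hydroxy)methyl]-1H-indole-1-carboxylate | CC1(C)OC(=O)C(=C(O)c2cn(C(=O)OC(C)(C)C)c3ccccc23)C(=O)O1
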